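The retrosynthesis first cuts the two ring–CH2 bonds of the prenyl groups (at position 5 of ring A and position 3 of ring B), each back to a 1,1-dimethylallyl ether on the neighbouring 4-oxygen, then those two O–CMe2 bonds, and last the bond between C1 and ring A.
Locants: chain C1 (C=O), C2 (carbinol), C3 (CH2); ring A is the 2,4-dihydroxyphenyl on C1 and ring B the 4-hydroxyphenyl on C3, each ring numbered from the carbon that carries the chain.
Enabling feature: each prenyl group sits ortho to a phenolic oxygen (position 5 of ring A beside its 4-hydroxyl, position 3 of ring B beside its 4-hydroxyl), which is the relationship an aromatic [3,3] shift of an O-bound tertiary allyl unit produces.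
Forward: a ring-A aryl-lithium is joined to a tyrosine-derived C2–C3–ring-B Weinreb amide, the benzyl ethers are removed, both para phenols are O-propargylated and semihydrogenated, the ring-A 2-oxygen is silylated, one thermal step sets both prenyl groups, and fluoride frees the target; no ring is formed anywhere.
Stereochemistry: the only stereocentre, C2 (R), comes from O-benzyl-D-tyrosine by diazotisation with retention and is carried as a silyl ether through every later step.

Key step: step 10

Assumption: O-benzyl-D-tyrosine 1 is taken as a purchased peptide building block; it would otherwise be one step from D-tyrosine by benzylation of its copper(II) chelate.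

Step 1
Reactants: 1 O-benzyl-D-tyrosine
Product: 4 (R)-3-[4-(benzyloxy)phenyl]-2-hydroxypropanoic acid, via diazonium carboxylate 2 (not isolated), via α-lactone 3 (not isolated)
Conditions: NaNO2, 1 M H2SO4, H2O/1,4-dioxane, 0 °C to rt
Reagents that add atoms: water, O
Why: Diazotisation of the α-amino acid replaces NH2 by OH with net retention, because the neighbouring carboxylate expels N2 from 2 with inversion to α-lactone 3 and water opens 3 at C2 with a second inversion, so the R configuration of 1 should be carried into 4.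

Step 2
Reactants: 4 (R)-3-[4-(benzyloxy)phenyl]-2-hydroxypropanoic acid
Product: 5 (R)-3-[4-(benzyloxy)phenyl]-2-hydroxy-N-methoxy-N-methylpropanamide
Conditions: MeNHOMe·HCl, EDC·HCl, HOBt, N-methylmorpholine, CH2Cl2, 0 °C to rt
Reagents that add atoms: N,O-dimethylhydroxylamine hydrochloride, Cl.CNOC
Why: Carbodiimide/HOBt amide coupling acylates the far more nucleophilic hydroxylamine nitrogen in preference to the secondary hydroxyl, and an α-hydroxy acid has no azlactone pathway to racemisation, so the Weinreb amide should form with C2 unchanged.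

Step 3
Reactants: 5 (R)-3-[4-(benzyloxy)phenyl]-2-hydroxy-N-methoxy-N-methylpropanamide
Product: 6 (R)-3-[4-(benzyloxy)phenyl]-2-(tert-butyldimethylsilyloxy)-N-methoxy-N-methylpropanamide
Conditions: TBSCl, imidazole, DMF, rt
Reagents that add atoms: tert-butyldimethylsilyl chloride, CC(C)(C)[Si](C)(C)Cl
Why: Imidazole-promoted silylation of a secondary alcohol is routine and breaks no bond at C2, and the silyl ether removes the acidic O–H ahead of the organolithium step and keeps the C2 oxygen out of the later etherification.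

Step 4
Reactants: 7 4-bromoresorcinol
Product: 8 2,4-bis(benzyloxy)-1-bromobenzene
Conditions: BnBr, K2CO3, DMF, rt
Reagents that add atoms: benzyl bromide, BrCc1ccccc1
Why: Twofold Williamson ether synthesis on both phenoxides gives benzyl ethers that tolerate butyllithium and are later removed by neutral hydrogenolysis.

Step 5
Reactants: 8 2,4-bis(benzyloxy)-1-bromobenzene; 6 (R)-3-[4-(benzyloxy)phenyl]-2-(tert-butyldimethylsilyloxy)-N-methoxy-N-methylpropanamide
Product: 11 (R)-1-[2,4-bis(benzyloxy)phenyl]-3-[4-(benzyloxy)phenyl]-2-(tert-butyldimethylsilyloxy)propan-1-one, via aryl-lithium 9 (not isolated), via tetrahedral lithium adduct 10 (not isolated)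
Conditions: 8 (1.3 equiv), n-BuLi, THF, −78 °C; then 6, −78 to −40 °C; AcOH quench
Reagents that add atoms: none
Why: Bromine–lithium exchange gives aryl-lithium 9, which adds only once to the amide because the N-methoxy lithium chelate 10 holds the tetrahedral stage until the quench (Weinreb ketone synthesis), and the low temperature should keep C2 from being deprotonated.

Step 6
Reactants: 11 (R)-1-[2,4-bis(benzyloxy)phenyl]-3-[4-(benzyloxy)phenyl]-2-(tert-butyldimethylsilyloxy)propan-1-one
Product: 12 (R)-2-(tert-butyldimethylsilyloxy)-1-(2,4-dihydroxyphenyl)-3-(4-hydroxyphenyl)propan-1-one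
Conditions: H2 (1 atm), 10% Pd/C, EtOAc, rt
Reagents that add atoms: none
Why: Palladium-catalysed hydrogenolysis cleaves the three aryl benzyl ethers to toluene under neutral conditions that should spare the electron-rich aryl ketone and the secondary silyl ether.

Step 7
Reactants: 12 (R)-2-(tert-butyldimethylsilyloxy)-1-(2,4-dihydroxyphenyl)-3-(4-hydroxyphenyl)propan-1-one; 13 3-chloro-3-methylbut-1-yne
Product: 14 (R)-2-(tert-butyldimethylsilyloxy)-1-[2-hydroxy-4-(2-methylbut-3-yn-2-yloxy)phenyl]-3-[4-(2-methylbut-3-yn-2-yloxy)phenyl]propan-1-one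
Conditions: 13 (2.4 equiv), DBU (3 equiv), CuCl2·2H2O (1 mol %), MeCN, 0 °C
Reagents that add atoms: none
Why: Copper-catalysed propargylic etherification of phenols with a tertiary propargyl chloride and an amidine base (copper-acetylide-assisted substitution at the tertiary propargylic carbon) is the standard entry to aryl 1,1-dimethylpropargyl ethers; the two para phenols react, whereas the 2-hydroxyl of ring A, hydrogen-bonded to the C1 carbonyl, is much less nucleophilic and should stay free.

Step 8
Reactants: 14 (R)-2-(tert-butyldimethylsilyloxy)-1-[2-hydroxy-4-(2-methylbut-3-yn-2-yloxy)phenyl]-3-[4-(2-methylbut-3-yn-2-yloxy)phenyl]propan-1-one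
Product: 15 (R)-2-(tert-butyldimethylsilyloxy)-1-[2-hydroxy-4-(2-methylbut-3-en-2-yloxy)phenyl]-3-[4-(2-methylbut-3-en-2-yloxy)phenyl]propan-1-one
Conditions: H2 (1 atm), Lindlar catalyst, quinoline, EtOAc, rt
Reagents that add atoms: none
Why: Lindlar semihydrogenation poisoned with quinoline stops terminal alkynes at the vinyl stage and should leave the aryl ketone, the ethers and the silyl group untouched.

Step 9
Reactants: 15 (R)-2-(tert-butyldimethylsilyloxy)-1-[2-hydroxy-4-(2-methylbut-3-en-2-yloxy)phenyl]-3-[4-(2-methylbut-3-en-2-yloxy)phenyl]propan-1-one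
Product: 16 (R)-2-(tert-butyldimethylsilyloxy)-1-[2-(tert-butyldimethylsilyloxy)-4-(2-methylbut-3-en-2-yloxy)phenyl]-3-[4-(2-methylbut-3-en-2-yloxy)phenyl]propan-1-one
Conditions: TBSCl, imidazole, DMAP (cat.), DMF, rt
Reagents that add atoms: tert-butyldimethylsilyl chloride, CC(C)(C)[Si](C)(C)Cl
Why: Phenol silylation with silyl chloride and imidazole (DMAP catalysis for the hydrogen-bonded hydroxyl) caps the 2-oxygen of ring A, which deletes the O–H···O=C bond and places a bulky group next to position 3 of that ring before the rearrangement, while the weak base should not enolise C2.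

Step 10
Reactants: 16 (R)-2-(tert-butyldimethylsilyloxy)-1-[2-(tert-butyldimethylsilyloxy)-4-(2-methylbut-3-en-2-yloxy)phenyl]-3-[4-(2-methylbut-3-en-2-yloxy)phenyl]propan-1-one
Product: 18 (R)-2-(tert-butyldimethylsilyloxy)-1-[2-(tert-butyldimethylsilyloxy)-4-hydroxy-5-(3-methylbut-2-en-1-yl)phenyl]-3-[4-hydroxy-3-(3-methylbut-2-en-1-yl)phenyl]propan-1-one, via bis(ortho-dienone) 17 (not isolated)
Conditions: m-xylene (degassed), 135 °C, sealed tube, Ar
Reagents that add atoms: none
Why: Each aryl 1,1-dimethylallyl ether undergoes a concerted suprafacial [3,3]-sigmatropic shift through a chair-like six-membered transition state in which the terminal =CH2 carbon bonds to the ortho ring carbon as the O–CMe2 bond breaks, giving the ortho-dienone stage 17, whose sp3 ring CH centres vanish on tautomerisation to the phenols. This is the aromatic Claisen rearrangement, well known for tertiary allyl aryl ethers, which react at lower temperature than simple allyl ethers because of the gem-dimethyl group. No ring is closed and no lasting stereocentre is created; the existing C2 centre is a silyl-protected sp3 carbon away from the reacting atoms and should not enolise in a neutral hydrocarbon medium. The selectivity needed is regiochemical on ring A, position 5 over position 3: with the 2-oxygen silylated there is no hydrogen bond to fix the bond between positions 3 and 4 as the more olefinic one, the 2-oxygen acts as a plain meta donor that steers migration away from itself, and the tert-butyldimethylsilyl group crowds position 3. On ring B the two carbons flanking the ether oxygen (positions 3 and 5) are equivalent by symmetry, so migration to either gives the same product. The acid-free conditions should also keep the new ortho-prenyl phenols from cyclising to chromans and keep both silyl ethers in place.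

Step 11
Reactants: 18 (R)-2-(tert-butyldimethylsilyloxy)-1-[2-(tert-butyldimethylsilyloxy)-4-hydroxy-5-(3-methylbut-2-en-1-yl)phenyl]-3-[4-hydroxy-3-(3-methylbut-2-en-1-yl)phenyl]propan-1-one
Product: 19 Kanzonol Y, (R)-1-[2,4-dihydroxy-5-(3-methylbut-2-en-1-yl)phenyl]-2-hydroxy-3-[4-hydroxy-3-(3-methylbut-2-en-1-yl)phenyl]propan-1-one
Conditions: HF·pyridine, pyridine, THF, 0 °C to rt
Reagents that add atoms: none
Why: Fluoride-driven desilylation (formation of the strong Si–F bond) removes both the aryl and the secondary alkyl silyl ether, and the pyridine-buffered medium should be neither basic enough to enolise the α-hydroxy ketone nor acidic enough to close the ortho-prenyl phenols to chromans.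

Compound list
1 | O-benzyl-D-tyrosine, (R)-2-amino-3-[4-(benzyloxy)phenyl]propanoic acid | N[C@H](Cc1ccc(OCc2ccccc2)cc1)C(=O)O | starting material
2 | (R)-3-[4-(benzyloxy)phenyl]-2-diazoniopropanoate (diazonium carboxylate, not isolated) | N#[N+][C@H](Cc1ccc(OCc2ccccc2)cc1)C(=O)[O-] | intermediate
3 | (S)-3-[4-(benzyloxy)benzyl]oxiran-2-one (α-lactone, not isolated) | O=C1O[C@H]1Cc1ccc(OCc2ccccc2)cc1 | intermediate
4 | (R)-3-[4-(benzyloxy)phenyl]-2-hydroxypropanoic acid | O[C@H](Cc1ccc(OCc2ccccc2)cc1)C(=O)O | intermediate
5 | (R)-3-[4-(benzyloxy)phenyl]-2-hydroxy-N-methoxy-N-methylpropanamide | O[C@H](Cc1ccc(OCc2ccccc2)cc1)C(=O)N(C)OC | intermediate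
6 | (R)-3-[4-(benzyloxy)phenyl]-2-(tert-butyldimethylsilyloxy)-N-methoxy-N-methylpropanamide | CC(C)(C)[Si](C)(C)O[C@H](Cc1ccc(OCc2ccccc2)cc1)C(=O)N(C)OC | intermediate
7 | 4-bromoresorcinol (4-bromobenzene-1,3-diol) | Oc1ccc(Br)c(O)c1 | starting material
8 | 2,4-bis(benzyloxy)-1-bromobenzene | Brc1ccc(OCc2ccccc2)cc1OCc1ccccc1 | intermediate
9 | [2,4-bis(benzyloxy)phenyl]lithium (not isolated) | [Li]c1ccc(OCc2ccccc2)cc1OCc1ccccc1 | intermediate
10 | lithium (2R)-1-[2,4-bis(benzyloxy)phenyl]-3-[4-(benzyloxy)phenyl]-2-(tert-butyldimethylsilyloxy)-1-[methoxy(methyl)amino]propan-1-olate (tetrahedral adduct, C1 undefined, not isolated) | CC(C)(C)[Si](C)(C)O[C@H](Cc1ccc(OCc2ccccc2)cc1)C(O[Li])(N(C)OC)c1ccc(OCc2ccccc2)cc1OCc1ccccc1 | intermediate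
11 | (R)-1-[2,4-bis(benzyloxy)phenyl]-3-[4-(benzyloxy)phenyl]-2-(tert-butyldimethylsilyloxy)propan-1-one | CC(C)(C)[Si](C)(C)O[C@H](Cc1ccc(OCc2ccccc2)cc1)C(=O)c1ccc(OCc2ccccc2)cc1OCc1ccccc1 | intermediate
12 | (R)-2-(tert-butyldimethylsilyloxy)-1-(2,4-dihydroxyphenyl)-3-(4-hydroxyphenyl)propan-1-one | CC(C)(C)[Si](C)(C)O[C@H](Cc1ccc(O)cc1)C(=O)c1ccc(O)cc1O | intermediate
13 | 3-chloro-3-methylbut-1-yne | C#CC(C)(C)Cl | starting material
14 | (R)-2-(tert-butyldimethylsilyloxy)-1-[2-hydroxy-4-(2-methylbut-3-yn-2-yloxy)phenyl]-3-[4-(2-methylbut-3-yn-2-yloxy)phenyl]propan-1-one | C#CC(C)(C)Oc1ccc(C[C@@H](O[Si](C)(C)C(C)(C)C)C(=O)c2ccc(OC(C)(C)C#C)cc2O)cc1 | intermediate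
15 | (R)-2-(tert-butyldimethylsilyloxy)-1-[2-hydroxy-4-(2-methylbut-3-en-2-yloxy)phenyl]-3-[4-(2-methylbut-3-en-2-yloxy)phenyl]propan-1-one | C=CC(C)(C)Oc1ccc(C[C@@H](O[Si](C)(C)C(C)(C)C)C(=O)c2ccc(OC(C)(C)C=C)cc2O)cc1 | intermediate
16 | (R)-2-(tert-butyldimethylsilyloxy)-1-[2-(tert-butyldimethylsilyloxy)-4-(2-methylbut-3-en-2-yloxy)phenyl]-3-[4-(2-methylbut-3-en-2-yloxy)phenyl]propan-1-one | C=CC(C)(C)Oc1ccc(C[C@@H](O[Si](C)(C)C(C)(C)C)C(=O)c2ccc(OC(C)(C)C=C)cc2O[Si](C)(C)C(C)(C)C)cc1 | intermediate
17 | bis(ortho-dienone) from 16, both prenyl units on ring carbon (position 5 of ring A and position 3 of ring B sp3, configuration undefined), the 4-oxygen of each ring as C=O (not isolated) | CC(C)=CCC1C=C(C[C@@H](O[Si](C)(C)C(C)(C)C)C(=O)C2=CC(CC=C(C)C)C(=O)C=C2O[Si](C)(C)C(C)(C)C)C=CC1=O | intermediate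
18 | (R)-2-(tert-butyldimethylsilyloxy)-1-[2-(tert-butyldimethylsilyloxy)-4-hydroxy-5-(3-methylbut-2-en-1-yl)phenyl]-3-[4-hydroxy-3-(3-methylbut-2-en-1-yl)phenyl]propan-1-one | CC(C)=CCc1cc(C[C@@H](O[Si](C)(C)C(C)(C)C)C(=O)c2cc(CC=C(C)C)c(O)cc2O[Si](C)(C)C(C)(C)C)ccc1O | intermediate
19 | Kanzonol Y, (R)-1-[2,4-dihydroxy-5-(3-methylbut-2-en-1-yl)phenyl]-2-hydroxy-3-[4-hydroxy-3-(3-methylbut-2-en-1-yl)phenyl]propan-1-one | CC(C)=CCc1cc(C[C@@H](O)C(=O)c2cc(CC=C(C)C)c(O)cc2O)ccc1O | target

Total step count: 11.
Longest linear sequence: 10 steps (steps 1–3 and 5–11, from 1 to 19); step 4 is a one-step side branch.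

Steps most likely to fail

Step 10. The allyl unit on ring A may migrate in part to position 3, between the two oxygens, instead of position 5. The ring-A ether, whose para-acyl phenoxide is a stabilised leaving group, may also ionise and shed isoprene before the sigmatropic shift, so the twofold rearrangement would not converge on one product. The fallback takes ring A out of the rearrangement and lets ring B alone rearrange; it sets out from 6 and comes back to the route at 19. Hydrogenolysis of 6 (H2, Pd/C, EtOAc) should give the phenol amide F1. Copper-catalysed etherification of F1 with 13 (DBU, CuCl2 cat., MeCN, 0 °C) should give the propargyl ether F2, and Lindlar semihydrogenation the tertiary allyl ether F3. Separately, purchased 4,6-dibromoresorcinol is converted with MOMCl and iPr2NEt in CH2Cl2 into the symmetric bis-MOM dibromide F4. Single bromine–lithium exchange on F4 (n-BuLi, 1.0 equiv, THF, −78 °C), then CuBr·SMe2 (cat.) and prenyl bromide, should give the prenylated bromide F5. Because the two bromines of F4 are equivalent, the prenyl group can only end up at the carbon that becomes position 5 of ring A. A second exchange on F5 and addition to F3 at −78 °C should give the ketone F6. Heating F6 in m-xylene at 135 °C rearranges ring B only, to the ring-B-prenylated phenol F7. Dilute HCl in MeOH at rt then removes the two MOM ethers and the C2 silyl ether to give 19.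

Step 7. DBU may slowly remove the C2 proton of the aryl ketone and erode its configuration, or excess reagent may push etherification onto the chelated 2-hydroxyl of ring A. The fallback replaces propargylation plus semihydrogenation by a base-free palladium-catalysed allylic etherification; it sets out from 12 and comes back at 15, so that 14 and step 8 are bypassed. 2-Methylbut-3-en-2-ol is converted (n-BuLi, then isobutyl chloroformate, THF, −78 °C to rt) into isobutyl 2-methylbut-3-en-2-yl carbonate F8. Treating 12 with F8 (2.4 equiv) and Pd(PPh3)4 (cat.) in THF at 0 °C to rt (Tsuji–Trost decarboxylative O-allylation) should deliver the branched tertiary aryl ethers of both para phenols, that is 15.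

Step 5. The hindered, ortho-alkoxy aryl-lithium may act as a base toward the amide (deprotonation at C2 or at the N-methoxy group) instead of adding, so conversion would stay low and C2 could be compromised. The fallback adds the same nucleophile to the more electrophilic aldehyde and then oxidises; it sets out from 6 and comes back at 11. Reduction of 6 with DIBAL-H (CH2Cl2, −78 °C) should give the aldehyde F9, which is used at once to avoid racemisation. Addition of 9 (from 8 and n-BuLi, THF, −78 °C) should give the carbinol F10 as a mixture at C1 that does not matter. Dess–Martin oxidation (NaHCO3, CH2Cl2, rt) removes the new centre and gives 11.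

Further compounds
F1 | step 10 | (R)-2-(tert-butyldimethylsilyloxy)-3-(4-hydroxyphenyl)-N-methoxy-N-methylpropanamide | CC(C)(C)[Si](C)(C)O[C@H](Cc1ccc(O)cc1)C(=O)N(C)OC
F2 | step 10 | (R)-2-(tert-butyldimethylsilyloxy)-N-methoxy-N-methyl-3-[4-(2-methylbut-3-yn-2-yloxy)phenyl]propanamide | CC(C)(C)[Si](C)(C)O[C@H](Cc1ccc(OC(C)(C)C#C)cc1)C(=O)N(C)OC
F3 | step 10 | (R)-2-(tert-butyldimethylsilyloxy)-N-methoxy-N-methyl-3-[4-(2-methylbut-3-en-2-yloxy)phenyl]propanamide | CC(C)(C)[Si](C)(C)O[C@H](Cc1ccc(OC(C)(C)C=C)cc1)C(=O)N(C)OC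
F4 | step 10 | 1,5-dibromo-2,4-bis(methoxymethoxy)benzene | COCOc1cc(OCOC)c(Br)cc1Br
F5 | step 10 | 1-bromo-2,4-bis(methoxymethoxy)-5-(3-methylbut-2-en-1-yl)benzene | COCOc1cc(OCOC)c(CC=C(C)C)cc1Br
F6 | step 10 | (R)-1-[2,4-bis(methoxymethoxy)-5-(3-methylbut-2-en-1-yl)phenyl]-2-(tert-butyldimethylsilyloxy)-3-[4-(2-methylbut-3-en-2-yloxy)phenyl]propan-1-one | C=CC(C)(C)Oc1ccc(C[C@@H](O[Si](C)(C)C(C)(C)C)C(=O)c2cc(CC=C(C)C)c(OCOC)cc2OCOC)cc1
F7 | step 10 | (R)-1-[2,4-bis(methoxymethoxy)-5-(3-methylbut-2-en-1-yl)phenyl]-2-(tert-butyldimethylsilyloxy)-3-[4-hydroxy-3-(3-methylbut-2-en-1-yl)phenyl]propan-1-one | CC(C)=CCc1cc(C[C@@H](O[Si](C)(C)C(C)(C)C)C(=O)c2cc(CC=C(C)C)c(OCOC)cc2OCOC)ccc1O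
F8 | step 7 | isobutyl 2-methylbut-3-en-2-yl carbonate | C=CC(C)(C)OC(=O)OCC(C)C
F9 | step 5 | (R)-3-[4-(benzyloxy)phenyl]-2-(tert-butyldimethylsilyloxy)propanal | CC(C)(C)[Si](C)(C)O[C@H](Cc1ccc(OCc2ccccc2)cc1)C=O
F10 | step 5 | (2R)-1-[2,4-bis(benzyloxy)phenyl]-3-[4-(benzyloxy)phenyl]-2-(tert-butyldimethylsilyloxy)propan-1-ol (C1 mixture) | CC(C)(C)[Si](C)(C)O[C@H](Cc1ccc(OCc2ccccc2)cc1)C(O)c1ccc(OCc2ccccc2)cc1OCc1ccccc1
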